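## The problem

The target 27 is an ent-labdane, named here with labdane numbering: ring A is C1–C5 and C10, ring B is C5–C10, C19 is the acid on C4, C20 the methyl on C10, C17 the methylene on C8, and C11–C15 (with C16 on C13) the chain on C9. The two rings are trans-fused, and two quaternary carbons, C4 and C10, sit 1,3 to each other with the C19 carboxyl and the C20 methyl axial on the same face and H5 on the other. The five stereocentres are C4 (R), C5 (S), C9 (R), C10 (S) and C13 (R). Nothing in the molecule can set C4, so it needs a C–C bond formation at a fully substituted carbon under absolute control. Once C4 is fixed, C5 can follow by equilibration beside a C10 carbonyl, C10 by a ring closure steered by the ring A chair, and C9 by epimerisation beside a C8 carbonyl. C13 is insulated from the rings by two methylenes and has to be bought. The exocyclic C8=C17 alkene will not survive acid or the oxidants that make a carboxyl group, the primary acetate will not survive base or reducing metals, and a neopentyl axial C19 ester is very hard to hydrolyse, so the acid should appear as the free acid from a non-ester precursor. The enabling feature is that C4 carries a methyl and lies β to C10 through C5: ring A is 3-methylcyclohex-2-enone 4 with C10 as the carbonyl, C4 can receive a one-carbon acid surrogate by conjugate addition, and the C5 enolate so formed can pick up C6.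

## Retrosynthesis

**C15–O acetyl and silyl ether (27 ⇒ 26 ⇒ 25).** The acetate is taken off first in the retrosynthetic sense because it would not survive the alkoxide, ylide and dissolving-metal steps before it. Hydroxy acid 26 and its silyl ether 25 differ from the target only at C15. The forward steps are a desilylation and a selective O-acetylation of a primary alcohol beside a hindered acid.

**C20–S, C8=C17 and C19 (25 ⇒ 24 ⇒ 23 ⇒ 22).** The C20 methyl is traced to a phenylsulfonylmethyl group (24), which is what makes C10 electrophilic earlier and costs one reductive step to remove. The C8 methylene is traced to the ketone of 23, which acidifies C9 for ring closure and epimerisation. The C19 acid is traced to the ethynyl group of 22, the smallest carbon substituent that survives organometallic and basic steps. The order is forced: the alkyne must be cleaved oxidatively while no alkene is present, so acid formation precedes methylenation. The sulfone is removed only after the alkyne is gone, so that the C20 radical has no syn-axial alkyne to add to.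

**C9–C10, ring B (22 ⇒ 20).** Cutting C9–C10 pairs a natural nucleophile (C9, α to the C8 ketone) with a natural electrophile (C10, β to the sulfone of an exocyclic vinyl sulfone). The neighbouring cuts C5–C10 and C8–C9 offer no such polarity. An endocyclic ring A enone as acceptor would force axial bond formation and a cis fusion. The exocyclic acceptor in 20 lets C9 bond equatorially, which gives the trans-decalin with the sulfonylmethyl group axial. Ketone 20 is monocyclic with only the C4, C5 and C13 centres. The forward reaction must be a 6-exo Michael addition under equilibrating base.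

**C8–C9 (20 ⇒ 12 + 17).** The C8 ketone is cut into aldehyde 12 and the chain bromide 17 (Grignard addition, then oxidation). This puts the whole C9–C15 unit with C13 into one piece. Bromide 17 comes from (R)-citronellol 13 through silyl ether 14 and alcohol 16 by cleaving the trisubstituted alkene, with no bond at C13 touched.

**C8 oxidation level and C10=C20 (12 ⇒ 11 ⇒ 9 ⇒ 8).** Aldehyde 12 comes from alcohol 11 and this from the allyl group of 9 by anti-Markovnikov hydration. Vinyl sulfone 9 comes from ketone 8 by a Horner–Wadsworth–Emmons olefination. Olefinating first also masks the ketone during hydroboration and Grignard addition.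

**C4–C19 and C5–C6 (8 ⇒ 4 + 3 + 5).** Both bonds are cut at once, giving enone 4, alkynylalane 3 and allyl iodide 5. Alkylating a preformed 3,3-disubstituted cyclohexanone would go to C1, not C5; only the enolate born in the conjugate addition is regiodefined. The forward step must transfer the alkynyl group to one face of the enone under catalyst control and allylate the resulting enolate at carbon. Alane 3 is made from trimethylsilylacetylene 1.

## Roads not taken

**Alternative 1:** The cut is C3–C4 and C5–C10, so both rings close in one intramolecular Diels–Alder reaction of the open-chain trienal A1 (thermal or with Me2AlCl) to the octalin A2.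
- Merits: it is the most economical in ring construction; C4, C5 and C10 arise together from alkene geometry, and C9 and C13 are already in the chain.
- Weak points: the diene terminus C10 is disubstituted, so one substituent must sit inside the s-cis diene; the dienophile carbon C4 is also fully substituted, so two quaternary carbons form in one cycloaddition between two hindered termini. Face and endo/exo selection rest on the single C9 centre next to a ketal, and C9 itself must first be made enantioselectively in an acyclic setting. After the cycloaddition, A2 still needs formyl-to-methyl reduction at C18, oxidation of the C19 ether to the acid, ring alkene saturation, ketal removal and methylenation.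
- Comparison: A2 beats the chosen plan in convergence of ring formation. The chosen plan sets against this a catalytic, enantioselective construction of C4 on a known substrate class and a ring closure in which only one new bond has to form at a hindered carbon.

**Alternative 2:** The cut is C5–C10 and C8–C9, closing ring B by an intramolecular Diels–Alder reaction of the silyloxydiene enal A3 (Me2AlCl or heat) to the octalin A4.
- Merits: diene and dienophile are electronically matched; C5, C8, C9 and C10 are set in one step; and the C20 methyl is native, with no sulfone to remove. In this respect it is better than the chosen plan.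
- Weak points: the C4 quaternary centre must already be present in enantioenriched form in A3, so the hardest centre is moved, not solved. The new C5–C10 bond joins a carbon next to quaternary C4 to a β,β-disubstituted enal carbon. The chain beyond C11 must then be attached to A4 and its new alkene saturated. The C19 methyl ester of A4 is of the type that resists hydrolysis.
- Comparison: the chosen plan spends more steps on ring B, but it derives C4 from an achiral enone by catalysis and ends at the free acid without an ester cleavage.

**Alternative 3:** The cut is C4–C5 and C9–C10. Oxidation of the β-keto ester polyene A5 with Mn(OAc)3 and Cu(OAc)2 would close both rings by two 6-endo radical additions and turn the C8 radical into the exocyclic alkene of A6.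
- Merits: it is the shortest route on paper; the acetate, the full chain and the C8=C17 alkene are present as soon as the rings form.
- Weak points: the face of the C4 radical is controlled only by the ester auxiliary. The copper-mediated elimination can give endocyclic alkene isomers as well as the exocyclic one. The C3 ketone of A6 must be removed in the presence of the alkene and the acetate. The bulky auxiliary ester at the neopentyl C19 position must be cleaved without touching the acetate.
- Comparison: in step count this road is better. The chosen plan sets against it stereocentres fixed one at a time by well-understood elements, no alkene regiochemistry problem, no deoxygenation and no hindered ester cleavage.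

Key step: step 2

Remark (numbering): labdane numbering is used for positions; the compound list gives systematic names and SMILES.
Remark (assumption): the antipode of the chiral carbene ligand that sends the alkynyl group to the enone face giving the (R) quaternary centre of 8 is used; both antipodes are accessible from the two enantiomers of the diamine backbone.

## Route

Step 1
Reactants: 1 trimethylsilylacetylene
Product: 3 diisobutyl[(trimethylsilyl)ethynyl]aluminium, via lithium (trimethylsilyl)acetylide 2 (not isolated)
Conditions: n-BuLi, hexanes/THF, −78 → 0 °C; then i-Bu2AlCl, 0 °C → rt; solution used directly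
Reagents that add atoms: diisobutylaluminium chloride, CC(C)C[Al](Cl)CC(C)C
Why: Deprotonation of the terminal alkyne and lithium-to-aluminium transmetalation (salt metathesis) give the mixed alane, in which the alkynyl group is the only sp-bound and therefore transferable ligand.

Step 2
Reactants: 3 diisobutyl[(trimethylsilyl)ethynyl]aluminium; 4 3-methylcyclohex-2-en-1-one; 5 allyl iodide
Product: 8 (2R,3R)-2-allyl-3-methyl-3-[(trimethylsilyl)ethynyl]cyclohexan-1-one, via aluminium enolate 6 (not isolated), via lithium aluminate enolate 7 (not isolated)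
Conditions: Cu(OTf)2 (5 mol%), chiral sulfonate-bearing imidazolinium salt (5 mol%, premetalated with Ag2O), THF, −30 → 4 °C; then MeLi, DMPU, −78 °C; allyl iodide, −78 → 0 °C; aq. potassium sodium tartrate; DBU (cat.), toluene, rt if the C5 epimer is present
Reagents that add atoms: none
Why: The alkynyl group passes from aluminium to the carbene-bound copper centre and is delivered to C4 of the aluminium-activated enone on the face fixed by the ligand, leaving the diisobutylaluminium enolate 6 with its double bond only between C5 and C10. The closest known reaction type is the copper–carbene-catalysed enantioselective conjugate addition of silylalkynylaluminium reagents to β-methyl cyclic enones, joined here to the long-known alkylation of aluminium enolates after conversion into lithium aluminates with MeLi. MeLi turns 6 into aluminate 7, which is nucleophilic enough to attack allyl iodide at carbon (SN2) and so forms C5–C6. No ring is closed. C4 is set by the catalyst (enantiofacial control on a prochiral enone). C5 is set by the substrate: attack anti to the proximal C4 methyl and, decisively, base equilibration beside the ketone both lead to the isomer with axial alkynyl and equatorial allyl, so the two groups end cis. The step needs 1,4- over 1,2-addition and alkynyl over isobutyl transfer, which the copper catalyst and the sp-hybridised migrating group secure. It also needs a single allylation at C5 and not at C1, which the regiospecific enolate, the low temperature and the reactive iodide secure.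

Step 3
Reactants: 8 (2R,3R)-2-allyl-3-methyl-3-[(trimethylsilyl)ethynyl]cyclohexan-1-one
Product: 9 {[(E)-[(2R,3R)-2-allyl-3-methyl-3-[(trimethylsilyl)ethynyl]cyclohexylidene]methyl]sulfonyl}benzene
Conditions: (EtO)2P(O)CH2SO2Ph, n-BuLi, THF, −78 °C → rt (reflux if slow)
Reagents that add atoms: diethyl [(phenylsulfonyl)methyl]phosphonate, CCOP(=O)(CS(=O)(=O)c1ccccc1)OCC
Why: Horner–Wadsworth–Emmons olefination of the C10 ketone gives the exocyclic vinyl sulfone, with the sulfonyl group expected anti to the substituted C5; either geometry serves because C10 becomes sp3 later, and the non-basic phosphate by-product leaves the product conjugated.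

Step 4
Reactants: 9 {[(E)-[(2R,3R)-2-allyl-3-methyl-3-[(trimethylsilyl)ethynyl]cyclohexylidene]methyl]sulfonyl}benzene
Product: 11 3-[(1R,2E,6R)-6-methyl-2-[(phenylsulfonyl)methylidene]-6-[(trimethylsilyl)ethynyl]cyclohexyl]propan-1-ol, via B-alkyl-9-BBN adduct 10 (not isolated)
Conditions: 9-BBN, THF, 0 °C → rt; then 30% H2O2, aq. NaOAc, 0 °C → rt
Reagents that add atoms: hydrogen peroxide, OO
Why: Hydroboration–oxidation; 9-BBN adds anti-Markovnikov to the monosubstituted alkene far faster than to the electron-poor trisubstituted vinyl sulfone or the flanked silylalkyne, and the buffered peroxide avoids nucleophilic epoxidation and desilylation.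

Step 5
Reactants: 11 3-[(1R,2E,6R)-6-methyl-2-[(phenylsulfonyl)methylidene]-6-[(trimethylsilyl)ethynyl]cyclohexyl]propan-1-ol
Product: 12 3-[(1R,2E,6R)-6-methyl-2-[(phenylsulfonyl)methylidene]-6-[(trimethylsilyl)ethynyl]cyclohexyl]propanal
Conditions: DMP (triacetoxyperiodinane), NaHCO3, CH2Cl2, 0 °C → rt
Reagents that add atoms: none
Why: Periodinane oxidation of a primary alcohol stops at the aldehyde under neutral buffered conditions and leaves the sulfone and alkyne alone.

Step 6
Reactants: 13 (R)-citronellol
Product: 14 tert-butyl{[(3R)-3,7-dimethyloct-6-en-1-yl]oxy}dimethylsilane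
Conditions: TBSCl, imidazole, CH2Cl2, 0 °C → rt
Reagents that add atoms: tert-butyldimethylsilyl chloride, CC(C)(C)[Si](C)(C)Cl
Why: Standard silylation of a primary alcohol; the silyl ether is chosen to outlast Grignard, alkoxide, ruthenium tetroxide, ylide and amalgam conditions.

Step 7
Reactants: 14 tert-butyl{[(3R)-3,7-dimethyloct-6-en-1-yl]oxy}dimethylsilane
Product: 16 (4R)-6-[(tert-butyldimethylsilyl)oxy]-4-methylhexan-1-ol, via aldehyde 15 (not isolated)
Conditions: O3, CH2Cl2/MeOH, −78 °C; then NaBH4, −78 °C → rt
Reagents that add atoms: ozone, [O-][O+]=O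
Why: Ozonolysis with reductive work-up cleaves the only alkene and reduces the aldehyde in the same flask; the stereocentre is two carbons away and untouched.

Step 8
Reactants: 16 (4R)-6-[(tert-butyldimethylsilyl)oxy]-4-methylhexan-1-ol
Product: 17 {[(3R)-6-bromo-3-methylhexyl]oxy}(tert-butyl)dimethylsilane
Conditions: CBr4, PPh3, imidazole, CH2Cl2, 0 °C
Reagents that add atoms: carbon tetrabromide, BrC(Br)(Br)Br
Why: Appel bromination replaces the primary hydroxyl by SN2 under near-neutral conditions that the silyl ether tolerates.

Step 9
Reactants: 17 {[(3R)-6-bromo-3-methylhexyl]oxy}(tert-butyl)dimethylsilane; 12 3-[(1R,2E,6R)-6-methyl-2-[(phenylsulfonyl)methylidene]-6-[(trimethylsilyl)ethynyl]cyclohexyl]propanal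
Product: 19 (7R)-9-[(tert-butyldimethylsilyl)oxy]-7-methyl-1-[(1R,2E,6R)-6-methyl-2-[(phenylsulfonyl)methylidene]-6-[(trimethylsilyl)ethynyl]cyclohexyl]nonan-3-ol (both C3 epimers), via Grignard reagent 18 (not isolated)
Conditions: Mg (I2 cat.), THF, 40 °C; then 12, THF, −78 °C; aq. NH4Cl
Reagents that add atoms: none
Why: Grignard 1,2-addition forms the C8–C9 bond; at −78 °C the aldehyde reacts far faster than the β,β-disubstituted vinyl sulfone, and the new carbinol centre is removed in the next step.

Step 10
Reactants: 19 (7R)-9-[(tert-butyldimethylsilyl)oxy]-7-methyl-1-[(1R,2E,6R)-6-methyl-2-[(phenylsulfonyl)methylidene]-6-[(trimethylsilyl)ethynyl]cyclohexyl]nonan-3-ol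
Product: 20 (7R)-9-[(tert-butyldimethylsilyl)oxy]-7-methyl-1-[(1R,2E,6R)-6-methyl-2-[(phenylsulfonyl)methylidene]-6-[(trimethylsilyl)ethynyl]cyclohexyl]nonan-3-one
Conditions: DMP (triacetoxyperiodinane), NaHCO3, CH2Cl2, rt
Reagents that add atoms: none
Why: Periodinane oxidation of the secondary alcohol gives the C8 ketone without base, so the vinyl sulfone stays in conjugation until the cyclisation.

Step 11
Reactants: 20 (7R)-9-[(tert-butyldimethylsilyl)oxy]-7-methyl-1-[(1R,2E,6R)-6-methyl-2-[(phenylsulfonyl)methylidene]-6-[(trimethylsilyl)ethynyl]cyclohexyl]nonan-3-one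
Product: 22 (1S,4aR,5R,8aS)-1-[(3R)-5-[(tert-butyldimethylsilyl)oxy]-3-methylpentyl]-5-ethynyl-5-methyl-8a-[(phenylsulfonyl)methyl]octahydronaphthalen-2(1H)-one, via silylalkyne decalone 21 (not isolated)
Conditions: t-BuOK (0.3 equiv), t-BuOH/THF, 0 °C → rt; then MeOH, K2CO3, rt
Reagents that add atoms: none
Why: Intramolecular Michael addition (6-exo-trig) of the equilibrating ketone enolate to the vinyl sulfone, where only the C9 enolate can close a six-membered ring; C9 should bond to C10 from the equatorial side of the ring A chair, away from the axial alkynyl on C4, which puts the sulfonylmethyl group axial and gives the trans fusion, while the C9 chain settles equatorial by epimerisation beside the ketone; methoxide then cleaves the C(sp)–Si bond, and the quaternary C4 prevents alkyne isomerisation.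

Step 12
Reactants: 22 (1S,4aR,5R,8aS)-1-[(3R)-5-[(tert-butyldimethylsilyl)oxy]-3-methylpentyl]-5-ethynyl-5-methyl-8a-[(phenylsulfonyl)methyl]octahydronaphthalen-2(1H)-one
Product: 23 (1R,4aS,5S,8aR)-5-[(3R)-5-[(tert-butyldimethylsilyl)oxy]-3-methylpentyl]-1-methyl-6-oxo-4a-[(phenylsulfonyl)methyl]decahydronaphthalene-1-carboxylic acid
Conditions: RuCl3·xH2O (cat.), NaIO4, NaHCO3, MeCN/EtOAc/H2O, 0 °C → rt
Reagents that add atoms: sodium periodate, [Na+].[O-]I(=O)(=O)=O; water, O
Why: Ruthenium tetroxide oxidative cleavage of a terminal alkyne gives the carboxylic acid with loss of the terminal carbon as CO2; no alkene is present at this stage, and ketone, sulfone and silyl ether are inert to the buffered oxidant.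

Step 13
Reactants: 23 (1R,4aS,5S,8aR)-5-[(3R)-5-[(tert-butyldimethylsilyl)oxy]-3-methylpentyl]-1-methyl-6-oxo-4a-[(phenylsulfonyl)methyl]decahydronaphthalene-1-carboxylic acid
Product: 24 (1R,4aR,5R,8aR)-5-[(3R)-5-[(tert-butyldimethylsilyl)oxy]-3-methylpentyl]-1-methyl-6-methylidene-4a-[(phenylsulfonyl)methyl]decahydronaphthalene-1-carboxylic acid
Conditions: Ph3PCH3Br, t-BuOK (excess ylide), THF, 0 → 60 °C
Reagents that add atoms: methyltriphenylphosphonium bromide, C[P+](c1ccccc1)(c1ccccc1)c1ccccc1.[Br-]
Why: Wittig methylenation of the hindered C8 ketone with excess ylide, the first equivalent being spent on the carboxylate; the ylide is too weak a base to deprotonate beside the sulfone, and any C9 epimerisation returns to the equatorial isomer.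

Step 14
Reactants: 24 (1R,4aR,5R,8aR)-5-[(3R)-5-[(tert-butyldimethylsilyl)oxy]-3-methylpentyl]-1-methyl-6-methylidene-4a-[(phenylsulfonyl)methyl]decahydronaphthalene-1-carboxylic acid
Product: 25 (1R,4aS,5R,8aS)-5-[(3R)-5-[(tert-butyldimethylsilyl)oxy]-3-methylpentyl]-1,4a-dimethyl-6-methylidenedecahydronaphthalene-1-carboxylic acid
Conditions: Na/Hg (6% Na), Na2HPO4, MeOH/THF, −20 °C → rt
Reagents that add atoms: none
Why: Reductive desulfonylation by electron transfer: the sulfone radical anion loses benzenesulfinate, and the C20 radical is reduced and protonated to the methyl group; the isolated 1,1-disubstituted alkene, the carboxylate and the silyl ether are inert, and the alkyne that could have trapped the radical is already gone.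

Step 15
Reactants: 25 (1R,4aS,5R,8aS)-5-[(3R)-5-[(tert-butyldimethylsilyl)oxy]-3-methylpentyl]-1,4a-dimethyl-6-methylidenedecahydronaphthalene-1-carboxylic acid
Product: 26 (1R,4aS,5R,8aS)-5-[(3R)-5-hydroxy-3-methylpentyl]-1,4a-dimethyl-6-methylidenedecahydronaphthalene-1-carboxylic acid
Conditions: TBAF, THF, rt; aq. NH4Cl
Reagents that add atoms: none
Why: Fluoride-induced Si–O cleavage frees the primary alcohol without acid, so the exocyclic alkene does not migrate.

Step 16
Reactants: 26 (1R,4aS,5R,8aS)-5-[(3R)-5-hydroxy-3-methylpentyl]-1,4a-dimethyl-6-methylidenedecahydronaphthalene-1-carboxylic acid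
Product: 27 (1R,4aS,5R,8aS)-5-[(3R)-5-acetoxy-3-methylpentyl]-1,4a-dimethyl-6-methylidenedecahydronaphthalene-1-carboxylic acid
Conditions: Ac2O, pyridine, DMAP (cat.), CH2Cl2, rt; then H2O
Reagents that add atoms: acetic anhydride, CC(=O)OC(C)=O
Why: DMAP-catalysed acyl transfer acetylates the primary alcohol; the hindered tertiary acid forms at most a mixed anhydride, which the aqueous work-up hydrolyses.

## Compound list

1 | trimethylsilylacetylene | C#C[Si](C)(C)C | starting material
2 | lithium (trimethylsilyl)acetylide | [Li]C#C[Si](C)(C)C | intermediate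
3 | diisobutyl[(trimethylsilyl)ethynyl]aluminium | CC(C)C[Al](CC(C)C)C#C[Si](C)(C)C | intermediate
4 | 3-methylcyclohex-2-en-1-one | CC1=CC(=O)CCC1 | starting material
5 | allyl iodide | C=CCI | starting material
6 | diisobutylaluminium (3R)-3-methyl-3-[(trimethylsilyl)ethynyl]cyclohex-1-en-1-olate | CC(C)C[Al](CC(C)C)OC1=C[C@](C)(C#C[Si](C)(C)C)CCC1 | intermediate
7 | lithium diisobutyl(methyl){[(3R)-3-methyl-3-[(trimethylsilyl)ethynyl]cyclohex-1-en-1-yl]oxy}aluminate | [Li+].C[Al-](CC(C)C)(CC(C)C)OC1=C[C@](C)(C#C[Si](C)(C)C)CCC1 | intermediate
8 | (2R,3R)-2-allyl-3-methyl-3-[(trimethylsilyl)ethynyl]cyclohexan-1-one | O=C1CCC[C@@](C)(C#C[Si](C)(C)C)[C@H]1CC=C | intermediate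
9 | {[(E)-[(2R,3R)-2-allyl-3-methyl-3-[(trimethylsilyl)ethynyl]cyclohexylidene]methyl]sulfonyl}benzene | O=S(=O)(c1ccccc1)/C=C1\CCC[C@@](C)(C#C[Si](C)(C)C)[C@H]1CC=C | intermediate
10 | 9-{3-[(1R,2E,6R)-6-methyl-2-[(phenylsulfonyl)methylidene]-6-[(trimethylsilyl)ethynyl]cyclohexyl]propyl}-9-borabicyclo[3.3.1]nonane | O=S(=O)(c1ccccc1)/C=C1\CCC[C@@](C)(C#C[Si](C)(C)C)[C@H]1CCCB1C2CCCC1CCC2 | intermediate
11 | 3-[(1R,2E,6R)-6-methyl-2-[(phenylsulfonyl)methylidene]-6-[(trimethylsilyl)ethynyl]cyclohexyl]propan-1-ol | O=S(=O)(c1ccccc1)/C=C1\CCC[C@@](C)(C#C[Si](C)(C)C)[C@H]1CCCO | intermediate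
12 | 3-[(1R,2E,6R)-6-methyl-2-[(phenylsulfonyl)methylidene]-6-[(trimethylsilyl)ethynyl]cyclohexyl]propanal | O=S(=O)(c1ccccc1)/C=C1\CCC[C@@](C)(C#C[Si](C)(C)C)[C@H]1CCC=O | intermediate
13 | (R)-citronellol, (3R)-3,7-dimethyloct-6-en-1-ol | CC(C)=CCC[C@@H](C)CCO | starting material
14 | tert-butyl{[(3R)-3,7-dimethyloct-6-en-1-yl]oxy}dimethylsilane | CC(C)=CCC[C@@H](C)CCO[Si](C)(C)C(C)(C)C | intermediate
15 | (4R)-6-[(tert-butyldimethylsilyl)oxy]-4-methylhexanal | O=CCC[C@@H](C)CCO[Si](C)(C)C(C)(C)C | intermediate
16 | (4R)-6-[(tert-butyldimethylsilyl)oxy]-4-methylhexan-1-ol | OCCC[C@@H](C)CCO[Si](C)(C)C(C)(C)C | intermediate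
17 | {[(3R)-6-bromo-3-methylhexyl]oxy}(tert-butyl)dimethylsilane | BrCCC[C@@H](C)CCO[Si](C)(C)C(C)(C)C | intermediate
18 | [(4R)-6-[(tert-butyldimethylsilyl)oxy]-4-methylhexyl]magnesium bromide | Br[Mg]CCC[C@@H](C)CCO[Si](C)(C)C(C)(C)C | intermediate
19 | (7R)-9-[(tert-butyldimethylsilyl)oxy]-7-methyl-1-[(1R,2E,6R)-6-methyl-2-[(phenylsulfonyl)methylidene]-6-[(trimethylsilyl)ethynyl]cyclohexyl]nonan-3-ol (C3 epimers) | O=S(=O)(c1ccccc1)/C=C1\CCC[C@@](C)(C#C[Si](C)(C)C)[C@H]1CCC(O)CCC[C@@H](C)CCO[Si](C)(C)C(C)(C)C | intermediate
20 | (7R)-9-[(tert-butyldimethylsilyl)oxy]-7-methyl-1-[(1R,2E,6R)-6-methyl-2-[(phenylsulfonyl)methylidene]-6-[(trimethylsilyl)ethynyl]cyclohexyl]nonan-3-one | O=S(=O)(c1ccccc1)/C=C1\CCC[C@@](C)(C#C[Si](C)(C)C)[C@H]1CCC(=O)CCC[C@@H](C)CCO[Si](C)(C)C(C)(C)C | intermediate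
21 | (1S,4aR,5R,8aS)-1-[(3R)-5-[(tert-butyldimethylsilyl)oxy]-3-methylpentyl]-5-methyl-8a-[(phenylsulfonyl)methyl]-5-[(trimethylsilyl)ethynyl]octahydronaphthalen-2(1H)-one | O=C1CC[C@H]2[C@@](CS(=O)(=O)c3ccccc3)(CCC[C@@]2(C)C#C[Si](C)(C)C)[C@@H]1CC[C@@H](C)CCO[Si](C)(C)C(C)(C)C | intermediate
22 | (1S,4aR,5R,8aS)-1-[(3R)-5-[(tert-butyldimethylsilyl)oxy]-3-methylpentyl]-5-ethynyl-5-methyl-8a-[(phenylsulfonyl)methyl]octahydronaphthalen-2(1H)-one | O=C1CC[C@H]2[C@@](CS(=O)(=O)c3ccccc3)(CCC[C@@]2(C)C#C)[C@@H]1CC[C@@H](C)CCO[Si](C)(C)C(C)(C)C | intermediate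
23 | (1R,4aS,5S,8aR)-5-[(3R)-5-[(tert-butyldimethylsilyl)oxy]-3-methylpentyl]-1-methyl-6-oxo-4a-[(phenylsulfonyl)methyl]decahydronaphthalene-1-carboxylic acid | O=C1CC[C@H]2[C@@](CS(=O)(=O)c3ccccc3)(CCC[C@@]2(C)C(=O)O)[C@@H]1CC[C@@H](C)CCO[Si](C)(C)C(C)(C)C | intermediate
24 | (1R,4aR,5R,8aR)-5-[(3R)-5-[(tert-butyldimethylsilyl)oxy]-3-methylpentyl]-1-methyl-6-methylidene-4a-[(phenylsulfonyl)methyl]decahydronaphthalene-1-carboxylic acid | C=C1CC[C@H]2[C@@](CS(=O)(=O)c3ccccc3)(CCC[C@@]2(C)C(=O)O)[C@@H]1CC[C@@H](C)CCO[Si](C)(C)C(C)(C)C | intermediate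
25 | (1R,4aS,5R,8aS)-5-[(3R)-5-[(tert-butyldimethylsilyl)oxy]-3-methylpentyl]-1,4a-dimethyl-6-methylidenedecahydronaphthalene-1-carboxylic acid | C=C1CC[C@H]2[C@@](C)(CCC[C@@]2(C)C(=O)O)[C@@H]1CC[C@@H](C)CCO[Si](C)(C)C(C)(C)C | intermediate
26 | (1R,4aS,5R,8aS)-5-[(3R)-5-hydroxy-3-methylpentyl]-1,4a-dimethyl-6-methylidenedecahydronaphthalene-1-carboxylic acid | C=C1CC[C@H]2[C@@](C)(CCC[C@@]2(C)C(=O)O)[C@@H]1CC[C@@H](C)CCO | intermediate
27 | (1R,4aS,5R,8aS)-5-[(3R)-5-acetoxy-3-methylpentyl]-1,4a-dimethyl-6-methylidenedecahydronaphthalene-1-carboxylic acid | C=C1CC[C@H]2[C@@](C)(CCC[C@@]2(C)C(=O)O)[C@@H]1CC[C@@H](C)CCOC(C)=O | target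

## Step count and least certain steps

Total: 16 steps. Longest linear sequence: 13 steps (steps 1–5 and 9–16, from trimethylsilylacetylene); the citronellol branch (steps 6–8) joins at step 9.

**Step 2 (key step).** The aluminium enolate may resist C-allylation even as its aluminate, proton transfer between enolate and product may move the site of alkylation or cause double allylation, and facial selection may be eroded with so slender a nucleophile. The fallback sets out from 4 and 3 and keeps the conjugate addition, but separates the second bond formation. The aluminate enolate 7 is O-acylated with allyl chloroformate and isolated as allyl (3R)-3-methyl-3-[(trimethylsilyl)ethynyl]cyclohex-1-en-1-yl carbonate F1. A Tsuji decarboxylative allylation with catalytic Pd(PPh3)4 in THF then delivers the allyl group to C5 regiospecifically under neutral conditions. After DBU equilibration of C5 the route is rejoined at 8.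

**Step 11.** Base may move the double bond out of conjugation into the ring faster than the enolate adds, C9 may attack the wrong face of C10 and give the cis fusion, and γ-deprotonation may epimerise C5. The fallback sets out from 20 and replaces the alkali enolate by a neutral enamine (Stork enamine Michael reaction). Ketone 20 is condensed with pyrrolidine under azeotropic removal of water to its pyrrolidine enamine F2. Heating in acetonitrile lets the C9 enamine carbon add to the vinyl sulfone without any base strong enough to deconjugate it. Aqueous acetic acid hydrolyses the iminium to 21, and K2CO3 in MeOH then gives 22.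

**Step 3.** The phosphonate anion may enolise the hindered, α-branched ketone instead of adding, returning ketone and scrambling C5. The fallback sets out from 8 and uses addition–elimination. Lithiated methyl phenyl sulfone, made less basic with CeCl3, adds to the C10 carbonyl to give the β-hydroxy sulfone {[1-hydroxy-2-allyl-3-methyl-3-[(trimethylsilyl)ethynyl]cyclohexyl]methyl}sulfonylbenzene F3. Trifluoroacetylation and DBU then induce E1cB elimination towards the sulfone and give 9.

**Step 13.** The basic ylide may enolise the hindered C8 ketone and stall, and prolonged heating with base risks ring opening by retro-Michael cleavage. The fallback sets out from 23 and uses a Peterson olefination. Me3SiCH2MgCl with CeCl3 adds to the ketone (one further equivalent for the acid) to give the β-hydroxysilane F6. Mild acid (BF3·OEt2, CH2Cl2, 0 °C) eliminates silanol and gives 24.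

**Step 12.** The oxidant may attack the CH2–O position of the silyl ether, or the acidic medium may cleave the silyl group, and cleavage may stop at the 1,2-dicarbonyl stage. The fallback sets out from 22 and divides the task into three mild steps. Semi-hydrogenation over Pd/CaCO3 poisoned with Pb(OAc)2 (quinoline, H2) gives the vinyl compound F4. Ozonolysis with PPh3 work-up gives the neopentyl aldehyde F5. Pinnick oxidation (NaClO2, NaH2PO4, 2-methylbut-2-ene) gives 23.

## Further compounds

F1 | step 2 | allyl (3R)-3-methyl-3-[(trimethylsilyl)ethynyl]cyclohex-1-en-1-yl carbonate | C=CCOC(=O)OC1=C[C@](C)(C#C[Si](C)(C)C)CCC1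
F2 | step 11 | pyrrolidine enamine of ketone 20 (C8=C9 isomer) | O=S(=O)(c1ccccc1)/C=C1\CCC[C@@](C)(C#C[Si](C)(C)C)[C@H]1CCC(N2CCCC2)=CCC[C@@H](C)CCO[Si](C)(C)C(C)(C)C
F3 | step 3 | {[(2R,3R)-2-allyl-1-hydroxy-3-methyl-3-[(trimethylsilyl)ethynyl]cyclohexyl]methyl}sulfonylbenzene (C1 epimers) | O=S(=O)(c1ccccc1)CC1(O)CCC[C@@](C)(C#C[Si](C)(C)C)[C@H]1CC=C
F4 | step 12 | (1S,4aR,5S,8aS)-1-[(3R)-5-[(tert-butyldimethylsilyl)oxy]-3-methylpentyl]-5-ethenyl-5-methyl-8a-[(phenylsulfonyl)methyl]octahydronaphthalen-2(1H)-one | O=C1CC[C@H]2[C@@](CS(=O)(=O)c3ccccc3)(CCC[C@@]2(C)C=C)[C@@H]1CC[C@@H](C)CCO[Si](C)(C)C(C)(C)C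
F5 | step 12 | (1R,4aS,5S,8aR)-5-[(3R)-5-[(tert-butyldimethylsilyl)oxy]-3-methylpentyl]-1-methyl-6-oxo-4a-[(phenylsulfonyl)methyl]decahydronaphthalene-1-carbaldehyde | O=C1CC[C@H]2[C@@](CS(=O)(=O)c3ccccc3)(CCC[C@@]2(C)C=O)[C@@H]1CC[C@@H](C)CCO[Si](C)(C)C(C)(C)C
F6 | step 13 | (1R,4aS,5S,8aR)-5-[(3R)-5-[(tert-butyldimethylsilyl)oxy]-3-methylpentyl]-6-hydroxy-1-methyl-4a-[(phenylsulfonyl)methyl]-6-[(trimethylsilyl)methyl]decahydronaphthalene-1-carboxylic acid (C6 epimers) | C[Si](C)(C)CC1(O)CC[C@H]2[C@@](CS(=O)(=O)c3ccccc3)(CCC[C@@]2(C)C(=O)O)[C@@H]1CC[C@@H](C)CCO[Si](C)(C)C(C)(C)C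
A1 | alternative 1 | open-chain trienal: (E)-2-(benzyloxymethyl)enal tethered through the C8 dioxolane and C9 to an (E)-4-methyl-1,3-diene | C=C/C=C(\C)[C@H](CC[C@@H](C)CCO[Si](C)(C)C(C)(C)C)C1(OCCO1)CC/C=C(/C=O)COCc1ccccc1
A2 | alternative 1 | trans-fused octalin with C18 aldehyde, C19 benzyloxymethyl and C8 dioxolane | O1CCOC12CC[C@H]3[C@@](C)(C=CC[C@@]3(C=O)COCc3ccccc3)[C@@H]2CC[C@@H](C)CCO[Si](C)(C)C(C)(C)C
A3 | alternative 2 | open-chain (E)-3-methylenal tethered through C1–C4 to an (E,E)-1-silyloxydiene, with the C4 quaternary methyl ester in place | O=C/C=C(\C)CCC[C@@](C)(C(=O)OC)/C=C/C=C/O[Si](C)(C)C(C)(C)C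
A4 | alternative 2 | trans-fused octalin with C11 aldehyde, C8 silyl ether and C19 methyl ester | [C@@H]1(O[Si](C)(C)C(C)(C)C)C=C[C@H]2[C@@](C)(CCC[C@@]2(C)C(=O)OC)[C@@H]1C=O
A5 | alternative 3 | open-chain α-methyl β-keto 8-phenylmenthyl ester (E,E)-diene with C15 acetate | CC(C(=O)O[C@H]1C[C@@H](C)CC[C@@H]1C(C)(C)c1ccccc1)C(=O)CC/C(C)=C/CC/C(C)=C/CC[C@@H](C)CCOC(C)=O
A6 | alternative 3 | 3-oxo bicyclic 8-phenylmenthyl ester with exocyclic methylene and C15 acetate | C=C1CC[C@H]2[C@@](C)(CCC(=O)[C@@]2(C)C(=O)O[C@H]2C[C@@H](C)CC[C@@H]2C(C)(C)c2ccccc2)[C@@H]1CC[C@@H](C)CCOC(C)=O
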